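Count the enzyme first.

- alder: substrate 0.13 M; enzyme 0.01 mol%; added ligand 34 µM; run made earlier
- flask: substrate 0.13 M; enzyme 0.01 mol%; added ligand 17 µM

- alder (time / min: product / %): 0.333: 8; 0.833: 13; 1.50: 22; 2.50: 33; 3.00: 36; 5.00: 44

(each reading ± 1.5 percentage points)

- apparent order in enzyme when 5.0% of the substrate are converted (percent change of the rate of making product for one percent more enzyme charged)

- what was read earlier has a scatter of 1.5 percentage points, one standard deviation
- no earlier run changes the charge of enzyme; that part of a forecast is a guess
- no earlier run changes the charge of added ligand; that part of a forecast is a guess

In this flask the enzyme stands at 13.0 µM, less than the added ligand at 17 µM. If the two bind one to one, the enzyme is the partner charged in the smaller amount. Call the cover the added ligand charged per enzyme charged 1.31, the value for this flask.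

Next read the alder run, and take its rates over to this flask as a rough guide. Suppose the early slowing there is enzyme being taken up by added ligand, though falling substrate could also produce it:

first rate, alder: 0.240 min⁻¹ of the charge
next rate, alder: 0.120 min⁻¹
time to the asked conversion: 0.208 min
share of enzyme taken by then: 0.0695

Write the balance: free enzyme plus enzyme taken equals the charge. While the ligand stands nearly unspent, the share taken at a fixed time does not depend on the enzyme charged. But the order is asked at a fixed conversion, which more enzyme reaches sooner, so there the share taken goes as one over the enzyme charged. My reckoning then gives one plus the share taken over the share free: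

order, my reckoning: 1.07

The weak link is that unspent ligand, since the cover is small. Reforge it: a share s of the enzyme spends s divided by the cover of the ligand, here 0.0531, far below its charge. My 1.07 stands.

The forecast says 1.1, higher than mine, and it grants of the ligand that “No run tests either case”.

The flask gives 0.77.

    substrate + enzyme → product + enzyme, rate k1*[substrate]^3*[enzyme]/(1 + ([substrate]/Kh1)^3) (0.130 M, k = 64000 M⁻³ s⁻¹)
    2 enzyme ⇌ resting dimer, settled at all times (K = 42000 M⁻¹)
    enzyme + added ligand ⇌ idle complex (K = 52000 M⁻¹, k = 560 M⁻¹ s⁻¹)

In this flask, twice the enzyme gives 1.65 times the rate. At 15.0 min the added ligand stands at 76.3% of its charge, so the spent part times the cover gives 31.0% of the enzyme. That is the idle complex, read at 31.0%, beside enzyme at 46.0% and resting dimer at 23.1%.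

The numbers in the tables were computed for an exercise.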